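**Retrosynthetic overview**

1. Ring numbering: O1, C2 (C=O), C3 (=CH2), C4 (CO2H), C5 (14-oxopentadecyl); the target is the cis (4S,5S) lactone. The route rests on the O1–C2(=O)–C3(=CH2) unit of this single five-membered ring: C2 lies between O1 and the methylene-bearing C3, so it is one CO inserted between a C5 hydroxyl and a terminal alkyne on C4.
2. Disconnection 1 (the only ring, formed in the key step): O1–C2 and C2–C3 by palladium-catalysed cyclocarbonylation of hydroxy enyne 18. The C4 carboxyl is carried as a vinyl group and unveiled afterwards (vinyl → CHO → CO2H, then ketal hydrolysis).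
3. Disconnection 2: the C4–alkyne bond by inverting opening of trans vinyl epoxide 15 at its allylic carbon. A trans epoxide opened with inversion gives the anti carbinol, which maps onto the cis lactone.
4. Disconnection 3: both stereocentres from Sharpless epoxidation of E allylic alcohol 11, then oxidation and Wittig methylenation.
5. Disconnection 4: the chain from pentadecanolide (methyl ketone via Weinreb amide, ketal, aldehyde, Horner–Wadsworth–Emmons homologation).

Key step: step 12

Remark: L-(+)-diethyl tartrate is taken as the ligand that gives the (2S,3S)-epoxy alcohol from an E-3-alkylallyl alcohol; with the D-(−)-ester the enantiomeric series would result.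

**Route**

Step 1
Reactants: 1 pentadecanolide; 2 N,O-dimethylhydroxylamine hydrochloride
Product: 3 15-hydroxy-N-methoxy-N-methylpentadecanamide
Conditions: MeNH(OMe)·HCl, AlMe3, CH2Cl2, 0 °C to rt; aq. HCl work-up
Reagents that add atoms: N,O-dimethylhydroxylamine hydrochloride (2), CNOC.Cl
Why: Weinreb aminolysis of a lactone, in which the chloro(methyl)aluminium amide formed in the flask should open the unstrained macrolactone to a hydroxy amide that cannot close again.

Step 2
Reactants: 3 15-hydroxy-N-methoxy-N-methylpentadecanamide; 4 methylmagnesium bromide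
Product: 5 16-hydroxyhexadecan-2-one
Conditions: MeMgBr (3 equiv), THF, 0 °C; aqueous work-up
Reagents that add atoms: methylmagnesium bromide (4), C[Mg]Br
Why: Weinreb ketone synthesis, in which the Grignard reagent (after deprotonating the hydroxyl) adds once to give a chelated tetrahedral adduct that releases the methyl ketone only on work-up.

Step 3
Reactants: 5 16-hydroxyhexadecan-2-one; 6 ethylene glycol
Product: 7 15,15-(ethylenedioxy)hexadecan-1-ol
Conditions: HOCH2CH2OH, p-TsOH (cat.), toluene, reflux, Dean–Stark
Reagents that add atoms: ethylene glycol (6), OCCO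
Why: Acid-catalysed ketalisation driven by azeotropic removal of water, which shields the ketone from the hydride, ylide and acetylide reagents used later.

Step 4
Reactants: 7 15,15-(ethylenedioxy)hexadecan-1-ol
Product: 8 15,15-(ethylenedioxy)hexadecanal
Conditions: TEMPO (cat.), PhI(OAc)2, CH2Cl2, rt
Reagents that add atoms: none
Why: Oxoammonium (TEMPO) oxidation of a primary alcohol, which should stop at the aldehyde in the absence of water and leave the ketal intact.

Step 5
Reactants: 8 15,15-(ethylenedioxy)hexadecanal; 9 triethyl phosphonoacetate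
Product: 10 ethyl (E)-17,17-(ethylenedioxy)octadec-2-enoate
Conditions: (EtO)2P(O)CH2CO2Et, NaH, THF, 0 °C to rt
Reagents that add atoms: triethyl phosphonoacetate (9), CCOC(=O)CP(=O)(OCC)OCC
Why: Horner–Wadsworth–Emmons olefination, which with a stabilised phosphonate anion and an unbranched aldehyde should give the E enoate.

Step 6
Reactants: 10 ethyl (E)-17,17-(ethylenedioxy)octadec-2-enoate
Product: 11 (E)-17,17-(ethylenedioxy)octadec-2-en-1-ol
Conditions: i-Bu2AlH (2.2 equiv), CH2Cl2, −78 °C; aq. sodium potassium tartrate
Reagents that add atoms: none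
Why: 1,2-Reduction of an enoate by the aluminium hydride, which should give the allylic alcohol without touching the alkene geometry or the ketal.

Step 7
Reactants: 11 (E)-17,17-(ethylenedioxy)octadec-2-en-1-ol
Product: 12 (2S,3S)-2,3-epoxy-17,17-(ethylenedioxy)octadecan-1-ol
Conditions: Ti(OiPr)4 (cat.), L-(+)-diethyl tartrate (cat.), t-BuOOH, 4 Å molecular sieves, CH2Cl2, −20 °C
Reagents that add atoms: tert-butyl hydroperoxide, CC(C)(C)OO
Why: Sharpless asymmetric epoxidation, in which syn oxygen transfer inside the titanium tartrate complex sets C2 and C3 together from the E alkene under ligand control of the face; these become C4 and C5 of the lactone.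

Step 8
Reactants: 12 (2S,3S)-2,3-epoxy-17,17-(ethylenedioxy)octadecan-1-ol
Product: 13 (2R,3S)-2,3-epoxy-17,17-(ethylenedioxy)octadecanal
Conditions: TEMPO (cat.), PhI(OAc)2, CH2Cl2, 0 °C to rt; used crude
Reagents that add atoms: none
Why: Oxoammonium oxidation under mild, non-basic conditions, which should give the epoxy aldehyde without epoxide opening or epimerisation at the α-carbon.

Step 9
Reactants: 13 (2R,3S)-2,3-epoxy-17,17-(ethylenedioxy)octadecanal; 14 methyltriphenylphosphonium bromide
Product: 15 (3S,4S)-3,4-epoxy-18,18-(ethylenedioxy)nonadec-1-ene (trans vinyl epoxide)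
Conditions: Ph3PCH3Br, KN(SiMe3)2, THF, −78 to 0 °C
Reagents that add atoms: methyltriphenylphosphonium bromide (14), C[P+](c1ccccc1)(c1ccccc1)c1ccccc1.[Br-]
Why: Wittig methylenation with the non-stabilised ylide at low temperature, which should convert the aldehyde into the vinyl group without touching the epoxide or its stereocentres.

Step 10
Reactants: 15 (3S,4S)-3,4-epoxy-18,18-(ethylenedioxy)nonadec-1-ene; 16 trimethylsilylacetylene
Product: 17 (3S,4S)-18,18-(ethylenedioxy)-3-[(trimethylsilyl)ethynyl]nonadec-1-en-4-ol
Conditions: Me3SiC≡CH, n-BuLi, THF, −78 °C; BF3·OEt2; then 15, −78 °C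
Reagents that add atoms: trimethylsilylacetylene (16), C#C[Si](C)(C)C
Why: Yamaguchi–Hirao alkynylation, in which the external alkynyl nucleophile attacks the BF3-complexed epoxide at the allylic carbon C3 (its C–O bond is loosened by the vinyl group) from the face opposite to oxygen, so that C3 is inverted and C4 is untouched to give the anti carbinol; an external nucleophile is chosen over an alkynylalane because a Lewis-acidic alane can deliver its alkynyl group to such an allylic carbon on the same face as the oxygen.

Step 11
Reactants: 17 (3S,4S)-18,18-(ethylenedioxy)-3-[(trimethylsilyl)ethynyl]nonadec-1-en-4-ol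
Product: 18 (3S,4S)-3-ethynyl-18,18-(ethylenedioxy)nonadec-1-en-4-ol
Conditions: K2CO3, MeOH, rt
Reagents that add atoms: none
Why: Methanolysis of the alkynyl–silicon bond, for which mild carbonate should suffice without isomerising the skipped enyne or touching the stereocentres.

Step 12
Reactants: 18 (3S,4S)-3-ethynyl-18,18-(ethylenedioxy)nonadec-1-en-4-ol; 19 carbon monoxide
Product: 20 cis-(4S,5S)-4-ethenyl-5-[14,14-(ethylenedioxy)pentadecyl]-3-methylideneoxolan-2-one
Conditions: PdCl2 (5 mol %), thiourea (10 mol %), CO (1–3 atm), acetone, 50 °C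
Reagents that add atoms: carbon monoxide (19), [C-]#[O+]
Why: Divalent palladium (PdCl2 kept in solution by thiourea), the C5 hydroxyl and CO should give an alkoxycarbonylpalladium chloride with loss of HCl, which forms O1–C2; the terminal alkyne on C4 then inserts syn into the Pd–C2 bond, which forms C2–C3, and the HCl set free cleaves the alkenyl–palladium bond to leave the exocyclic CH2 and return PdCl2, so the cycle needs neither oxidant nor base. The closest known reaction is the PdCl2/thiourea cyclocarbonylation of but-3-yn-1-ols, including ones branched at the propargylic carbon, to α-methylene-γ-butyrolactones. The lactone closes in the 5-exo-dig mode, because syn addition of palladium and C2 across the triple bond is possible only in the exo sense (an endo closure would demand a trans double bond in a six-membered ring). No stereocentre is created: C4 and C5 are spectators, and the anti arrangement of hydroxyl and ethynyl in 18 becomes the cis arrangement of side chain and vinyl group on the ring. The step needs the alkyne to react in preference to the C4 vinyl group, which lies at the same distance from O1; this is secured not by the tether but by the stronger binding and faster insertion of an alkyne at electrophilic palladium, and by the fact that only the alkenylpalladium from alkyne insertion can be protonolysed to turn the catalyst over. The near-neutral medium should leave the ketal and the doubly allylic C4 hydrogen untouched.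

Step 13
Reactants: 20 cis-(4S,5S)-4-ethenyl-5-[14,14-(ethylenedioxy)pentadecyl]-3-methylideneoxolan-2-one
Product: 23 cis-(4S,5S)-5-[14,14-(ethylenedioxy)pentadecyl]-3-methylidene-2-oxooxolane-4-carboxylic acid, via vicinal diol 21 (not isolated), via C4 aldehyde 22 (not isolated)
Conditions: OsO4 (2 mol %), NaIO4 (2.2 equiv), THF/H2O (pH 7 phosphate), 0 °C; extractive work-up; then NaClO2, NaH2PO4, 2-methyl-2-butene, t-BuOH/H2O, 0 °C
Reagents that add atoms: osmium tetroxide (oxygen carrier), O=[Os](=O)(=O)=O; sodium periodate, [Na+].[O-]I(=O)(=O)=O; sodium chlorite, [Na+].[O-]Cl=O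
Why: Lemieux–Johnson cleavage followed by Pinnick oxidation, in which electrophilic OsO4 should dihydroxylate the isolated vinyl group faster than the electron-poor exocyclic methylene, periodate cleaves the diol, and the doubly activated C4 aldehyde is oxidised at once under weakly acidic chlorite conditions so that its C4 hydrogen never meets base.

Step 14
Reactants: 23 cis-(4S,5S)-5-[14,14-(ethylenedioxy)pentadecyl]-3-methylidene-2-oxooxolane-4-carboxylic acid
Product: 24 allo-pertusaric acid
Conditions: 1 M HCl, THF, rt
Reagents that add atoms: water, O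
Why: Acid-catalysed hydrolysis of the dioxolane, which in dilute acid and without base should leave the lactone, the acrylate and the C4 configuration unchanged.

**Compound list**

1 | pentadecanolide (oxacyclohexadecan-2-one) | O=C1CCCCCCCCCCCCCCO1 | starting material
2 | N,O-dimethylhydroxylamine hydrochloride | CNOC.Cl | starting material
3 | 15-hydroxy-N-methoxy-N-methylpentadecanamide | CON(C)C(=O)CCCCCCCCCCCCCCO | intermediate
4 | methylmagnesium bromide | C[Mg]Br | starting material
5 | 16-hydroxyhexadecan-2-one | CC(=O)CCCCCCCCCCCCCCO | intermediate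
6 | ethylene glycol | OCCO | starting material
7 | 15,15-(ethylenedioxy)hexadecan-1-ol | CC1(CCCCCCCCCCCCCCO)OCCO1 | intermediate
8 | 15,15-(ethylenedioxy)hexadecanal | CC1(CCCCCCCCCCCCCC=O)OCCO1 | intermediate
9 | triethyl phosphonoacetate | CCOC(=O)CP(=O)(OCC)OCC | starting material
10 | ethyl (E)-17,17-(ethylenedioxy)octadec-2-enoate | CCOC(=O)/C=C/CCCCCCCCCCCCCC1(C)OCCO1 | intermediate
11 | (E)-17,17-(ethylenedioxy)octadec-2-en-1-ol | OC/C=C/CCCCCCCCCCCCCC1(C)OCCO1 | intermediate
12 | (2S,3S)-2,3-epoxy-17,17-(ethylenedioxy)octadecan-1-ol | OC[C@@H]1O[C@H]1CCCCCCCCCCCCCC2(C)OCCO2 | intermediate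
13 | (2R,3S)-2,3-epoxy-17,17-(ethylenedioxy)octadecanal | O=C[C@@H]1O[C@H]1CCCCCCCCCCCCCC2(C)OCCO2 | intermediate
14 | methyltriphenylphosphonium bromide | C[P+](c1ccccc1)(c1ccccc1)c1ccccc1.[Br-] | starting material
15 | (3S,4S)-3,4-epoxy-18,18-(ethylenedioxy)nonadec-1-ene | C=C[C@@H]1O[C@H]1CCCCCCCCCCCCCC2(C)OCCO2 | intermediate
16 | trimethylsilylacetylene | C#C[Si](C)(C)C | starting material
17 | (3S,4S)-18,18-(ethylenedioxy)-3-[(trimethylsilyl)ethynyl]nonadec-1-en-4-ol | O[C@@H](CCCCCCCCCCCCCC1(C)OCCO1)[C@H](C#C[Si](C)(C)C)C=C | intermediate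
18 | (3S,4S)-3-ethynyl-18,18-(ethylenedioxy)nonadec-1-en-4-ol | O[C@@H](CCCCCCCCCCCCCC1(C)OCCO1)[C@H](C#C)C=C | intermediate
19 | carbon monoxide | [C-]#[O+] | starting material
20 | cis-(4S,5S)-4-ethenyl-5-[14,14-(ethylenedioxy)pentadecyl]-3-methylideneoxolan-2-one | C=C1C(=O)O[C@@H](CCCCCCCCCCCCCC2(C)OCCO2)[C@H]1C=C | intermediate
21 | (4R,5S)-4-(1,2-dihydroxyethyl)-5-[14,14-(ethylenedioxy)pentadecyl]-3-methylideneoxolan-2-one, ring substituents cis as in 20, both epimers at the new carbinol carbon | C=C1C(=O)O[C@@H](CCCCCCCCCCCCCC2(C)OCCO2)[C@H]1C(O)CO | intermediate (not isolated)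
22 | cis-(4S,5S)-5-[14,14-(ethylenedioxy)pentadecyl]-3-methylidene-2-oxooxolane-4-carbaldehyde | C=C1C(=O)O[C@@H](CCCCCCCCCCCCCC2(C)OCCO2)[C@H]1C=O | intermediate (not isolated)
23 | cis-(4S,5S)-5-[14,14-(ethylenedioxy)pentadecyl]-3-methylidene-2-oxooxolane-4-carboxylic acid | C=C1C(=O)O[C@@H](CCCCCCCCCCCCCC2(C)OCCO2)[C@H]1C(=O)O | intermediate
24 | allo-pertusaric acid, (2S,3S)-4-methylidene-5-oxo-2-(14-oxopentadecyl)oxolane-3-carboxylic acid | C=C1C(=O)O[C@@H](CCCCCCCCCCCCCC(C)=O)[C@H]1C(=O)O | target

**Step count**

Total: 14 steps. Longest linear sequence: 14 steps (1 to 24).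

**Steps most likely to fail**

Step 10. The epoxide may be opened at the distal carbon or in the SN2′ sense, partial ionisation may erode the inversion at the allylic carbon, and BF3 may attack the ketal. Fallback: both stereocentres would be set by an Evans syn aldol reaction, setting out from aldehyde 8 and returning at 18.
- The dibutylboron dienolate of commercial (R)-4-benzyl-3-[(E)-but-2-enoyl]oxazolidin-2-one (n-Bu2BOTf, Et3N, CH2Cl2, −78 °C) should react at its α-carbon to give the syn α-vinyl aldol adduct F1.
- Silylation (TBSOTf, 2,6-lutidine) gives the silyl ether F2.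
- LiBH4 (THF, MeOH, 0 °C) removes the auxiliary to give the primary alcohol F3.
- Oxidation (TEMPO, PhI(OAc)2) gives the α-vinyl aldehyde F4, used at once.
- Corey–Fuchs homologation (CBr4, PPh3, CH2Cl2, 0 °C) gives the dibromoalkene F5.
- n-BuLi (THF, −78 °C) then water gives the silyl-protected enyne F6.
- Bu4NF in THF then gives 18.

Step 13. The osmium oxidant may also attack the exocyclic methylene, and the transient C4 aldehyde may enolise, which would epimerise C4 to the trans series or move the double bond into the ring. Fallback: the acrylate would be masked before the cleavage, setting out from 20 and returning at 23.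
- Conjugate addition of thiophenol (PhSH, cat. Et3N, THF, 0 °C) gives the phenylthiomethyl lactone F7.
- OsO4 (cat.)/NaIO4 cleaves the vinyl group and oxidises sulfur to the sulfoxide, giving the sulfinyl aldehyde F8, whose C4 hydrogen is now only singly activated.
- Chlorite oxidation gives the sulfinyl acid F9.
- Thermal syn elimination of benzenesulfenic acid (toluene, 110 °C), for which the only β-hydrogen is that on C3, restores the exocyclic methylene and gives 23.

Step 12. Turnover may stall through reduction of the catalyst to palladium metal, the vinyl group may compete for insertion, or a palladium hydride may migrate the C4 vinyl double bond. Fallback: the ring would be closed from a vinyl iodide under zerovalent palladium, setting out from 18 and returning at 20.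
- Stannylcupration of the terminal alkyne (Me3SnCu·SMe2, THF, MeOH, −78 °C) gives the 2-stannyl alkene F10.
- Iododestannylation (I2, CH2Cl2, 0 °C) gives the 2-iodoalkene F11.
- PdCl2(PPh3)2 (cat.), CO and K2CO3 in THF at 50 °C should then give 20 by oxidative addition, CO insertion and lactonisation by the C5 hydroxyl.

**Further compounds**

F1 | step 10 | (R)-4-benzyl-3-[(2R,3S)-2-ethenyl-17,17-(ethylenedioxy)-3-hydroxyoctadecanoyl]oxazolidin-2-one | O[C@@H](CCCCCCCCCCCCCC1(C)OCCO1)[C@H](C(=O)N2[C@H](Cc3ccccc3)COC2=O)C=C
F2 | step 10 | tert-butyldimethylsilyl ether of F1 at the C3 hydroxyl, (2R,3S) | CC(C)(C)[Si](C)(C)O[C@@H](CCCCCCCCCCCCCC1(C)OCCO1)[C@H](C(=O)N2[C@H](Cc3ccccc3)COC2=O)C=C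
F3 | step 10 | (2S,3S)-3-(tert-butyldimethylsilyloxy)-2-ethenyl-17,17-(ethylenedioxy)octadecan-1-ol | CC(C)(C)[Si](C)(C)O[C@@H](CCCCCCCCCCCCCC1(C)OCCO1)[C@H](CO)C=C
F4 | step 10 | (2R,3S)-3-(tert-butyldimethylsilyloxy)-2-ethenyl-17,17-(ethylenedioxy)octadecanal | CC(C)(C)[Si](C)(C)O[C@@H](CCCCCCCCCCCCCC1(C)OCCO1)[C@H](C=O)C=C
F5 | step 10 | (3S,4S)-4-(tert-butyldimethylsilyloxy)-3-(2,2-dibromoethenyl)-18,18-(ethylenedioxy)nonadec-1-ene | CC(C)(C)[Si](C)(C)O[C@@H](CCCCCCCCCCCCCC1(C)OCCO1)[C@H](C=C(Br)Br)C=C
F6 | step 10 | (3S,4S)-4-(tert-butyldimethylsilyloxy)-3-ethynyl-18,18-(ethylenedioxy)nonadec-1-ene | CC(C)(C)[Si](C)(C)O[C@@H](CCCCCCCCCCCCCC1(C)OCCO1)[C@H](C#C)C=C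
F7 | step 13 | 4-ethenyl-5-[14,14-(ethylenedioxy)pentadecyl]-3-[(phenylsulfanyl)methyl]oxolan-2-one, C4 and C5 as in 20, both C3 epimers | O=C1O[C@@H](CCCCCCCCCCCCCC2(C)OCCO2)[C@@H](C=C)C1CSc3ccccc3
F8 | step 13 | 5-[14,14-(ethylenedioxy)pentadecyl]-2-oxo-3-[(phenylsulfinyl)methyl]oxolane-4-carbaldehyde, C4 and C5 as in 20, mixed at C3 and sulfur | O=C1O[C@@H](CCCCCCCCCCCCCC2(C)OCCO2)[C@@H](C=O)C1CS(=O)c3ccccc3
F9 | step 13 | 5-[14,14-(ethylenedioxy)pentadecyl]-2-oxo-3-[(phenylsulfinyl)methyl]oxolane-4-carboxylic acid, C4 and C5 as in 23, mixed at C3 and sulfur | O=C1O[C@@H](CCCCCCCCCCCCCC2(C)OCCO2)[C@@H](C(=O)O)C1CS(=O)c3ccccc3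
F10 | step 12 | (3R,4S)-18,18-(ethylenedioxy)-3-[1-(trimethylstannyl)ethenyl]nonadec-1-en-4-ol | O[C@@H](CCCCCCCCCCCCCC1(C)OCCO1)[C@H](C(=C)[Sn](C)(C)C)C=C
F11 | step 12 | (3R,4S)-18,18-(ethylenedioxy)-3-(1-iodoethenyl)nonadec-1-en-4-ol | O[C@@H](CCCCCCCCCCCCCC1(C)OCCO1)[C@H](C(=C)I)C=C
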